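## Analysis of the target

Target 14 is a 2,2-dimethyl-2H-chromene whose benzene ring (ring A) carries a substituent on every carbon. Ring A is numbered C1 (methyl ester), C2 (free hydroxyl), C3 (prenyl), C4 (pyran oxygen O1'), C5 (bonded to pyran carbon C4') and C6 (2-(4-hydroxyphenyl)ethyl); the pyran (ring B) is completed by C4'=C3' and the gem-dimethyl carbon C2'. There is no stereocentre. The only stereochemical element in the route is the (E)-alkene of an open-chain precursor, which disappears when the ring-constrained cis alkene of ring B forms. The sensitive groups are the prenyl alkene, which lies between two phenolic oxygens and cyclizes onto either under strong acid or electrophilic halogen, the acid- and oxidant-sensitive chromene, the phenols, and a hindered, hydrogen-bonded salicylate ester. The difficulty is regiochemical: six different groups must stand in a fixed order on one ring, O2 and O4 must be told apart, and C6 is not reached by ordinary electrophilic substitution. The plan rests on the triad C4–C5–C6: when C5 carries iodine, one ortho neighbour (C4) is already oxygen-substituted and the other (C6) is the only C–H of ring A. That is the pattern a Catellani relay needs to alkylate C6 and then functionalize C5 in a single operation. The three pyran carbons can arrive at C5 as a tertiary allylic alcohol that closes onto O4 once the phenols are unmasked.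

## Retrosynthetic reasoning

**Ring B, O1'–C2' bond (14 ⇒ 13 ⇒ 12).** The pyran is opened at the bond between O1' and the gem-dimethyl carbon. This bond is tertiary, allylic and conjugated to an electron-rich arene, so it forms by simple ionization. Opening it exposes an (E)-3-hydroxy-3-methylbutenyl chain on C5, which is a Heck-type retron. The three MOM ethers of 12 are removed in the same acidic operation, passing through triphenol 13. The forward step has to free O4, ionize the carbinol, let the side chain rotate through the delocalized cation, and close the ring without protonating the prenyl alkene.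

**C6–CH2 and C5–C4' bonds (12 ⇒ 8 + 10 + 11).** These two bonds sit on adjacent ring carbons, and a single palladium cycle can form them in a set order. Cutting both reduces the hexasubstituted arene to iodide 8 and two simple partners, bromide 10 and alkene 11, so the arylethyl chain and the whole latent pyran are added in one convergent step. The forward reaction must alkylate C6–H before the C5–palladium bond is consumed; the C4 alkoxy group next to iodine enforces that order.

**Phenol protection (10 ⇒ 9, 8 ⇒ 7).** The phenols have to be masked for a carbonate-mediated coupling at 90 °C. MOM ethers are base-stable, small enough for the crowded ring, and fall off in the final acid step, so no separate deprotection stage is needed.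

**C3–CH2 bond of the prenyl group (7 ⇒ 6 ⇒ 5).** A prenyl group ortho to a phenol is the retron of an aromatic Claisen rearrangement of a 1,1-dimethylallyl ether. Cutting here replaces an unselective C-alkylation by a selective O-alkylation plus an intramolecular shift. With iodine already on C5, C3 is the only ortho carbon from which dienone 6 can rearomatize, so the iodide acts as a blocking group as well as the coupling handle.

**Tertiary allyl ether (5 ⇒ 4 ⇒ 2 + 3).** Tertiary allylic electrophiles alkylate phenols at their primary terminus, so the branched ether is reached through the alkyne. The O4–C bond is formed with propargylic chloride 3, and the alkyne of 4 is then semihydrogenated.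

**C5–I bond (2 ⇒ 1).** Iodine is introduced first, on the plain resorcylate 1, where no alkene is present and the directing effects of the two hydroxyls and the ester converge on C5.

## Alternatives that were turned down

**Alternative 1:** Ring A is dissected into a four-carbon unit (C1, C6, C5 and the carbon that becomes C2), the diazo enone A2, and a two-carbon unit (C3, C4), the siloxyalkyne A3.
- Forward key step: irradiation of A2 causes a Wolff shift that makes C5–C6 and gives a vinylketene. This adds [2+2] to A3 (C2–C3 and C4–C5). The cyclobutenone opens and the dienylketene closes (C1–C2), tautomerizing to phenol A1.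
- For: one step gives a pentasubstituted ring A with ester, free O2–H, prenyl, a silyl-differentiated O4 and the arylethyl chain in unambiguous positions. The conditions are neutral and leave the prenyl group alone.
- Against: C5 emerges as C–H, so ring B still has to be built. That means either halogenation beside a phenol and a prenyl alkene or a separate chromene annulation. A2 and A3 are each multi-step, sensitive compounds.
- Comparison: this route is stronger on regiochemical certainty and needs no hindered C–H palladation. The chosen route instead starts from a purchased arene, is shorter, and uses C5 as the coupling site rather than leaving it for late functionalization.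

**Alternative 2:** The C1–C6 and C2–C3 bonds are cut, leading to enone A5 and dimethyl malonate A6.
- Forward key step: under alkoxide, A6 adds to the β-carbon of A5, and the enolate of the methylene at C3 condenses with a malonate ester to close the cyclohexane-1,3-dione A4.
- For: the reagents are the cheapest of all the routes, the chemistry is classical and scalable, and the positions of the prenyl and arylethyl groups are fixed by the acyclic precursor.
- Against: A4 lies below the aromatic oxidation level. Dehydrogenation needs halogen- or quinone-type oxidants next to a prenyl alkene flanked by enol oxygens. The two trans stereocentres are made only to be erased. After aromatization O2 and O4 are undifferentiated and C5 is again C–H.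
- Comparison: this route is stronger on cost and on robustness of the C–C bond formation. The chosen route never leaves the aromatic oxidation level, needs no oxidant, and distinguishes O4 from O2 by the order of its first steps.

**Alternative 3:** The C1–C2 and C5–C6 bonds are cut by a cycloaddition between diene A8 and ynoate A9.
- Forward key step: the [4+2] adduct, a bicyclo[2.2.2]octadiene, loses its saturated bridge as 2-methylpropene A10 on heating and leaves the arene A7.
- For: regiochemistry follows from matching the oxygenated diene terminus with the ester-bearing alkyne carbon. The arene forms directly without an oxidant or a metal, and A8 derives from an inexpensive cyclic dione.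
- Against: a β-alkyl ynoate is a sluggish dienophile and A8 is fully substituted at one terminus, so high temperatures are expected. Silyl enol ethers and the prenyl group (ene pathways) are then at risk. Both ring oxygens carry the same labile silyl group in A7, and C5 is once more C–H.
- Comparison: this route equals Alternative 1 in regiocontrol and is stronger than the chosen route in not depending on a crowded C–H activation. The chosen route substitutes C5 and C6 in one step and is one step from the target afterwards.

Key step: step 7

Remark: the ring A locants C1–C6 defined in the analysis are used for all intermediates, whatever the locants in their systematic names. 3-Chloro-3-methylbut-1-yne (3) is taken as a purchased reagent.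

## Route

Step 1
Reactants: 1 methyl 2,4-dihydroxybenzoate
Product: 2 methyl 2,4-dihydroxy-5-iodobenzoate
Conditions: ICl (1.05 equiv), AcOH, rt
Reagents that add atoms: iodine monochloride, ClI
Why: Electrophilic aromatic iodination; C5 is para to the 2-hydroxyl, ortho to the 4-hydroxyl and unhindered, whereas C3 is squeezed between two oxygens and C6 is deactivated by the ester. One equivalent of the reagent limits di-iodination.

Step 2
Reactants: 2 methyl 2,4-dihydroxy-5-iodobenzoate; 3 3-chloro-3-methylbut-1-yne
Product: 4 methyl 2-hydroxy-5-iodo-4-[(2-methylbut-3-yn-2-yl)oxy]benzoate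
Conditions: DBU (1.3 equiv), CuCl2·2H2O (1 mol%), MeCN, 0 °C
Reagents that add atoms: none
Why: Copper-catalysed propargylic etherification, in which the phenoxide attacks the tertiary carbon of a copper-bound propargylic species. The 4-hydroxyl is the more acidic and the 2-hydroxyl is held in the hydrogen bond to the ester, so mono-etherification should occur at O4.

Step 3
Reactants: 4 methyl 2-hydroxy-5-iodo-4-[(2-methylbut-3-yn-2-yl)oxy]benzoate
Product: 5 methyl 2-hydroxy-5-iodo-4-[(2-methylbut-3-en-2-yl)oxy]benzoate
Conditions: H2 (1 atm, one equivalent taken up), Pd/CaCO3 poisoned with Pb(OAc)2 (Lindlar catalyst), quinoline, EtOAc, rt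
Reagents that add atoms: none
Why: Lindlar semihydrogenation; on the poisoned surface and without added base a terminal alkyne should be reduced well before the resulting alkene or the aryl C–I bond reacts.

Step 4
Reactants: 5 methyl 2-hydroxy-5-iodo-4-[(2-methylbut-3-en-2-yl)oxy]benzoate
Product: 7 methyl 2,4-dihydroxy-5-iodo-3-(3-methylbut-2-enyl)benzoate, via Claisen cyclohexadienone 6 (not isolated)
Conditions: PhNEt2, 140 °C
Reagents that add atoms: none
Why: Aromatic Claisen rearrangement; the [3,3] shift to C3 gives dienone 6, which enolizes to the phenol, and the allylic transposition turns the 1,1-dimethylallyl ether into a linear prenyl group. Iodine blocks C5, so C3 is the only ortho position from which rearomatization is possible, and the amine solvent buffers traces of acid that would ionize the tertiary ether.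

Step 5
Reactants: 7 methyl 2,4-dihydroxy-5-iodo-3-(3-methylbut-2-enyl)benzoate
Product: 8 methyl 5-iodo-2,4-bis(methoxymethoxy)-3-(3-methylbut-2-enyl)benzoate
Conditions: NaH (3 equiv), MOMCl (3 equiv), DMF, 0 °C → rt
Reagents that add atoms: chloromethyl methyl ether, COCCl
Why: Williamson-type acetalization of both phenoxides; the strong base is needed for the chelated, doubly flanked 2-hydroxyl, and the small electrophile reaches both hindered oxygens.

Step 6
Reactants: 9 4-(2-bromoethyl)phenol
Product: 10 1-(2-bromoethyl)-4-(methoxymethoxy)benzene
Conditions: MOMCl, iPr2NEt, CH2Cl2, 0 °C → rt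
Reagents that add atoms: chloromethyl methyl ether, COCCl
Why: MOM protection of a phenol under amine base; the weak, hindered base avoids phenoxide participation at the bromoethyl chain and E2 loss of HBr.

Step 7
Reactants: 8 methyl 5-iodo-2,4-bis(methoxymethoxy)-3-(3-methylbut-2-enyl)benzoate; 10 1-(2-bromoethyl)-4-(methoxymethoxy)benzene; 11 2-methylbut-3-en-2-ol
Product: 12 methyl 3-[(E)-3-hydroxy-3-methylbut-1-enyl]-4,6-bis(methoxymethoxy)-2-{2-[4-(methoxymethoxy)phenyl]ethyl}-5-(3-methylbut-2-enyl)benzoate
Conditions: Pd(OAc)2 (10 mol%), tri(2-furyl)phosphine (20 mol%), norbornene (2 equiv), Cs2CO3 (3 equiv), 10 (2 equiv), 11 (2 equiv), MeCN, 90 °C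
Reagents that add atoms: none
Why: Catellani reaction, a palladium/norbornene relay joining ortho C–H alkylation by a primary alkyl bromide to an ipso Mizoroki–Heck termination. Zerovalent palladium, formed from Pd(OAc)2 and the phosphine, inserts into the C5–I bond of 8, norbornene inserts into the aryl–palladium bond, and carbonate-assisted palladation of C6–H, the only ring hydrogen, gives a five-membered aryl–norbornyl palladacycle. Bromide 10 adds oxidatively to this palladacycle to give a tetravalent palladium species, and reductive elimination forms the C6–CH2 bond. With C4 (OMOM) and C6 (alkyl) now both flanking C5, steric pressure drives β-carbon elimination of norbornene and returns a divalent arylpalladium at C5, so alkylation necessarily precedes termination. This species inserts the monosubstituted alkene of 11 at its terminal carbon, and β-hydride elimination, possible only on the ring side because the carbinol carbon has no hydrogen, forms C5–C4' as the (E)-alkene. No ring is closed and no stereocentre is created; the alkene geometry follows from syn insertion and syn elimination through the less crowded rotamer. The trisubstituted prenyl alkene should not compete as Heck acceptor, the MOM ethers and the ester are inert to Cs2CO3 in MeCN, and the excess of 10 and 11 allows for some loss of 10 by elimination. The demanding point is that C6–H lies next to the ester, which makes this a hindered member of a well-established reaction class.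

Step 8
Reactants: 12 methyl 3-[(E)-3-hydroxy-3-methylbut-1-enyl]-4,6-bis(methoxymethoxy)-2-{2-[4-(methoxymethoxy)phenyl]ethyl}-5-(3-methylbut-2-enyl)benzoate
Product: 14 methyl 7-hydroxy-5-[2-(4-hydroxyphenyl)ethyl]-2,2-dimethyl-8-(3-methylbut-2-enyl)-2H-chromene-6-carboxylate, via triphenol allylic alcohol 13 (not isolated)
Conditions: 2 M aq. HCl, MeOH, 40 °C
Reagents that add atoms: none
Why: Acid-catalysed methanolysis of the three MOM acetals gives 13; its tertiary, aryl-conjugated allylic alcohol ionizes, the cation (an ortho-quinone methide after loss of the O4 proton) lets the side chain rotate, and O4 closes on C2' in an oxa-6π-type cyclization to the 2H-chromene. Only O4 is ortho to C5, so ring B can form in one sense only, and the carbinol ionizes under far milder acid than is needed to protonate the prenyl alkene. If ionization partly precedes loss of the MOM groups, the same product should result.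

## Compound list

1 | methyl 2,4-dihydroxybenzoate | COC(=O)c1ccc(O)cc1O | starting material
2 | methyl 2,4-dihydroxy-5-iodobenzoate | COC(=O)c1cc(I)c(O)cc1O | intermediate
3 | 3-chloro-3-methylbut-1-yne | CC(C)(Cl)C#C | starting material
4 | methyl 2-hydroxy-5-iodo-4-[(2-methylbut-3-yn-2-yl)oxy]benzoate | COC(=O)c1cc(I)c(OC(C)(C)C#C)cc1O | intermediate
5 | methyl 2-hydroxy-5-iodo-4-[(2-methylbut-3-en-2-yl)oxy]benzoate | COC(=O)c1cc(I)c(OC(C)(C)C=C)cc1O | intermediate
6 | methyl 2-hydroxy-5-iodo-3-(3-methylbut-2-enyl)-4-oxocyclohexa-1,5-diene-1-carboxylate (racemic at C3, not isolated) | COC(=O)C1=C(O)C(CC=C(C)C)C(=O)C(I)=C1 | intermediate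
7 | methyl 2,4-dihydroxy-5-iodo-3-(3-methylbut-2-enyl)benzoate | COC(=O)c1cc(I)c(O)c(CC=C(C)C)c1O | intermediate
8 | methyl 5-iodo-2,4-bis(methoxymethoxy)-3-(3-methylbut-2-enyl)benzoate | COC(=O)c1cc(I)c(OCOC)c(CC=C(C)C)c1OCOC | intermediate
9 | 4-(2-bromoethyl)phenol | Oc1ccc(CCBr)cc1 | starting material
10 | 1-(2-bromoethyl)-4-(methoxymethoxy)benzene | COCOc1ccc(CCBr)cc1 | intermediate
11 | 2-methylbut-3-en-2-ol | CC(C)(O)C=C | starting material
12 | methyl 3-[(E)-3-hydroxy-3-methylbut-1-enyl]-4,6-bis(methoxymethoxy)-2-{2-[4-(methoxymethoxy)phenyl]ethyl}-5-(3-methylbut-2-enyl)benzoate | COC(=O)c1c(CCc2ccc(OCOC)cc2)c(/C=C/C(C)(C)O)c(OCOC)c(CC=C(C)C)c1OCOC | intermediate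
13 | methyl 4,6-dihydroxy-3-[(E)-3-hydroxy-3-methylbut-1-enyl]-2-[2-(4-hydroxyphenyl)ethyl]-5-(3-methylbut-2-enyl)benzoate (not isolated) | COC(=O)c1c(CCc2ccc(O)cc2)c(/C=C/C(C)(C)O)c(O)c(CC=C(C)C)c1O | intermediate
14 | methyl 7-hydroxy-5-[2-(4-hydroxyphenyl)ethyl]-2,2-dimethyl-8-(3-methylbut-2-enyl)-2H-chromene-6-carboxylate | COC(=O)c1c(O)c(CC=C(C)C)c2c(c1CCc1ccc(O)cc1)C=CC(C)(C)O2 | target

## Step count and least certain steps

Total step count: 8. Longest linear sequence: 7 steps (steps 1, 2, 3, 4, 5, 7, 8); step 6 is a one-step side branch.

**Step 7 (key step).** Three processes could divert the reaction: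
- Palladation of C6–H may be slow because the site is flanked by the ester. The C5 arylpalladium species could then undergo direct Heck coupling without alkylation, or give norbornene-retaining by-products.
- Base-induced loss of HBr from 10 would consume the alkylating agent and generate a competing Heck acceptor.
- After alkylation, the C5 arylpalladium could attack the pendant aryl ring by intramolecular C–H arylation instead of inserting 11.

Fallback, setting out from 8 and returning at 12: the C6–H between ester and iodine is deprotonated with TMPMgCl·LiCl in THF at −20 °C to give chloro[2-iodo-6-(methoxycarbonyl)-3,5-bis(methoxymethoxy)-4-(3-methylbut-2-enyl)phenyl]magnesium F1. This is quenched with 1,2-dibromo-1,1,2,2-tetrachloroethane to give methyl 2-bromo-3-iodo-4,6-bis(methoxymethoxy)-5-(3-methylbut-2-enyl)benzoate F2. An ordinary Heck reaction of F2 with 11 (Pd(OAc)2, Bu4NCl, NaHCO3, DMF, 70 °C) should engage the C–I bond selectively and give methyl 2-bromo-3-[(E)-3-hydroxy-3-methylbut-1-enyl]-4,6-bis(methoxymethoxy)-5-(3-methylbut-2-enyl)benzoate F3. Bromide 10 is converted with Zn and LiCl in THF into bromo{2-[4-(methoxymethoxy)phenyl]ethyl}zinc F4. Negishi coupling of F3 with an excess of F4 (Pd(OAc)2 with a bulky dialkylbiarylphosphine, THF, 50 °C) should then deliver 12.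

**Step 3.** Hydrogenolysis of the aryl C–I bond, or over-reduction of the new alkene, could accompany the semihydrogenation on palladium. Fallback, setting out from 1 and returning at 5: 1 is etherified with 3 under the conditions of step 2 to give methyl 2-hydroxy-4-[(2-methylbut-3-yn-2-yl)oxy]benzoate F5. This is semihydrogenated before any halogen is present to give methyl 2-hydroxy-4-[(2-methylbut-3-en-2-yl)oxy]benzoate F6. Iodination of F6 with N-iodosuccinimide in MeCN at the position para to the free hydroxyl should then give 5.

**Step 4.** Ionization of the tertiary allyl ether with loss of the five-carbon unit could compete with the sigmatropic shift, as could migration toward the blocked C5 followed by loss of iodine. Fallback, setting out from 2 and returning at 7: the phenoxide of 2 is C-alkylated directly at C3 with 1-bromo-3-methylbut-2-ene in aqueous KOH (0 °C → rt). With C5 occupied by iodine, C3 is the only nucleophilic ring carbon; O-alkylated material is separated. No new intermediate is involved.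

**Step 8.** Protonation of the prenyl alkene and its capture by O2–H or O4–H (chroman formation) could occur, or the allylic cation could lose a proton toward a diene and oligomerize before O4 is free to close. Fallback, setting out from 8 and 10 and returning at 14: a Catellani ortho-alkylation with ipso-hydride termination (Pd(OAc)2, tri(2-furyl)phosphine, norbornene, Cs2CO3, HCO2Na, DMF, 90 °C) gives methyl 2,4-bis(methoxymethoxy)-6-{2-[4-(methoxymethoxy)phenyl]ethyl}-3-(3-methylbut-2-enyl)benzoate F7. Acidic methanolysis, now without an ionizable carbinol, gives methyl 2,4-dihydroxy-6-[2-(4-hydroxyphenyl)ethyl]-3-(3-methylbut-2-enyl)benzoate F8. Condensation of F8 with 3-methylbut-2-enal (ethylenediammonium diacetate, toluene, 110 °C) builds ring B at the only free position ortho to a ring A hydroxyl, by condensation and oxa-6π electrocyclization, and should give 14.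

## Further compounds

F1 | step 7 | chloro[2-iodo-6-(methoxycarbonyl)-3,5-bis(methoxymethoxy)-4-(3-methylbut-2-enyl)phenyl]magnesium (lithium chloride complex, not isolated) | COC(=O)c1c([Mg]Cl)c(I)c(OCOC)c(CC=C(C)C)c1OCOC
F2 | step 7 | methyl 2-bromo-3-iodo-4,6-bis(methoxymethoxy)-5-(3-methylbut-2-enyl)benzoate | COC(=O)c1c(Br)c(I)c(OCOC)c(CC=C(C)C)c1OCOC
F3 | step 7 | methyl 2-bromo-3-[(E)-3-hydroxy-3-methylbut-1-enyl]-4,6-bis(methoxymethoxy)-5-(3-methylbut-2-enyl)benzoate | COC(=O)c1c(Br)c(/C=C/C(C)(C)O)c(OCOC)c(CC=C(C)C)c1OCOC
F4 | step 7 | bromo{2-[4-(methoxymethoxy)phenyl]ethyl}zinc | COCOc1ccc(CC[Zn]Br)cc1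
F5 | step 3 | methyl 2-hydroxy-4-[(2-methylbut-3-yn-2-yl)oxy]benzoate | COC(=O)c1ccc(OC(C)(C)C#C)cc1O
F6 | step 3 | methyl 2-hydroxy-4-[(2-methylbut-3-en-2-yl)oxy]benzoate | COC(=O)c1ccc(OC(C)(C)C=C)cc1O
F0 | step 4 | none | none
F7 | step 8 | methyl 2,4-bis(methoxymethoxy)-6-{2-[4-(methoxymethoxy)phenyl]ethyl}-3-(3-methylbut-2-enyl)benzoate | COC(=O)c1c(CCc2ccc(OCOC)cc2)cc(OCOC)c(CC=C(C)C)c1OCOC
F8 | step 8 | methyl 2,4-dihydroxy-6-[2-(4-hydroxyphenyl)ethyl]-3-(3-methylbut-2-enyl)benzoate | COC(=O)c1c(CCc2ccc(O)cc2)cc(O)c(CC=C(C)C)c1O
A1 | alternative 1 | methyl 2-hydroxy-3-(3-methylbut-2-enyl)-4-(triisopropylsilyloxy)-6-{2-[4-(tert-butyldimethylsilyloxy)phenyl]ethyl}benzoate | COC(=O)c1c(O)c(CC=C(C)C)c(O[Si](C(C)C)(C(C)C)C(C)C)cc1CCc1ccc(O[Si](C)(C)C(C)(C)C)cc1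
A2 | alternative 1 | methyl (E)-3-{2-[4-(tert-butyldimethylsilyloxy)phenyl]ethyl}-5-diazo-4-oxopent-2-enoate | COC(=O)/C=C(\CCc1ccc(O[Si](C)(C)C(C)(C)C)cc1)C(=O)C=[N+]=[N-]
A3 | alternative 1 | triisopropyl[(5-methylhex-4-en-1-ynyl)oxy]silane | CC(C)=CCC#CO[Si](C(C)C)(C(C)C)C(C)C
A4 | alternative 2 | methyl trans-4-hydroxy-6-{2-[4-(methoxymethoxy)phenyl]ethyl}-3-(3-methylbut-2-enyl)-2-oxocyclohex-3-ene-1-carboxylate (racemic, one enantiomer drawn) | COC(=O)[C@H]1[C@H](CCc2ccc(OCOC)cc2)CC(O)=C(CC=C(C)C)C1=O
A5 | alternative 2 | (E)-1-[4-(methoxymethoxy)phenyl]-9-methyldeca-3,8-dien-5-one | COCOc1ccc(CC/C=C/C(=O)CCC=C(C)C)cc1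
A6 | alternative 2 | dimethyl malonate | COC(=O)CC(=O)OC
A7 | alternative 3 | methyl 3-(3-methylbut-2-enyl)-2,4-bis(trimethylsilyloxy)-6-{2-[4-(tert-butyldimethylsilyloxy)phenyl]ethyl}benzoate | COC(=O)c1c(O[Si](C)(C)C)c(CC=C(C)C)c(O[Si](C)(C)C)cc1CCc1ccc(O[Si](C)(C)C(C)(C)C)cc1
A8 | alternative 3 | 5,5-dimethyl-2-(3-methylbut-2-enyl)-1,3-bis(trimethylsilyloxy)cyclohexa-1,3-diene | CC(C)=CCC1=C(O[Si](C)(C)C)CC(C)(C)C=C1O[Si](C)(C)C
A9 | alternative 3 | methyl 5-[4-(tert-butyldimethylsilyloxy)phenyl]pent-2-ynoate | COC(=O)C#CCCc1ccc(O[Si](C)(C)C(C)(C)C)cc1
A10 | alternative 3 | 2-methylpropene | CC(C)=C
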